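## Structural features

The target is a flavone. A benzene ring A (C4a, C5, C6, C7, C8, C8a) is fused to a 4-pyranone ring C (O1, C2, C3, C4), and C2 carries a second benzene ring B through the C2–C1' bond. Ring A bears free hydroxyls at C5 and C6, a methoxy group at C7 and hydrogen at C8. Ring B bears methoxy groups at C2' and C5' and a free hydroxyl at C4'. There is no stereocentre and the C2–C1' bond rotates freely, so no stereochemical problem arises. The fragile parts are the C5/C6 catechol, which air oxidises to an ortho-quinone in basic medium, and the pyranone, which strong hydroxide opens at C2. The real difficulty is regiochemical: ring A is pentasubstituted with four adjacent heteroatom-bearing carbons, and of six oxygen substituents three must end free (O5, O6, O4') and three methylated (O7, O2', O5'). The feature exploited is that C8a carries O1 while the neighbouring C4a carries the acyl carbon C4. These are the two groups a carboxylic acid can deliver to the two carbons of an aryne, and the C5 oxygen next to C4a decides which aryne carbon receives which.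

## Logic of the disconnections

18 to 17: the O–CH3 bonds at O5 and O6 are cut last in the forward sense. The catechol is the sensitive part of 18, and a fully methylated ring A can come from a cheap symmetric arene, so ring A needs no differentiated protecting groups. The demand is high, because two of five methyl ethers must fall and three must stay. The selectivity has to come from the peri relation of O5 to the C4 carbonyl and from the doubly flanked, out-of-plane position of the C6 methoxy group. AlBr3 is preferred to AlCl3 because bromide is the better nucleophile for the second, non-peri cleavage.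

17 to 16: the O4'–CH2Ph bond is cut. The C4' phenol must be masked in the key step, since a phenoxide would compete with the carboxylate for the aryne, and a benzyl ether is inert to fluoride, base and heat. The forward step must remove benzyl without reducing C2=C3. It is placed before the Lewis-acid step so that no benzylic electrophile is present when the electron-rich rings meet AlBr3.

16 to 5 and 13: the bonds O1–C8a, C4–C4a and O1–C2 are cut, which removes ring C and splits the molecule into two halves of similar size. All three bonds form in one operation through 14 and 15, so ring C needs no separate construction. The forward step demands three things: carboxylate attack at the correct carbon of 14, acyl transfer faster than protonation of the aryl anion, and 6-endo rather than 5-exo closure of 15.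

5 to 2 to 1: the C–Si and O–SO2CF3 bonds are cut, then the C–Br bond. Silicon and triflate must sit on neighbouring carbons with silicon next to a methoxy group, and the bromine marks that carbon. Because 1 is symmetric, both positions ortho to its hydroxyl are equivalent and no positional isomer can arise. The demands are clean monobromination of a very electron-rich phenol and complete O-to-C silyl shift before triflation.

13 to 11 and 12: the C1'–C(sp) bond is cut. The three-carbon acid unit is available as 12, so the acid is reached in one step from an aryl iodide, one step fewer than an aldehyde homologation. The forward coupling must keep the carboxyl group.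

11 to 10 to 8 and 9, then 8 to 6: the C–I bond, the O–CH2Ph bond and the aryl C–O bond are cut in turn, the last one standing in place of the aryl–CHO bond of 6. The demands are iodination para to the benzyloxy group only, and aryl rather than hydride migration in the oxidation of 6.

## Other disconnections considered

Alternative 1: Ring B is built on a finished chromone instead of being brought in ready-made.
- Cut: C5'–C6', C1'–C2' and C2'–C3'.
- Forward key step (Dötz benzannulation): the terminal alkyne of 2-ethynyl-5,6,7-trimethoxychromen-4-one A1 would insert into the chromium carbene (CO)5Cr=C(OMe)C(OtBu)=CH2 A2, a CO ligand would follow, and the dienylketene would close to 2-[4-(tert-butoxy)-2-hydroxy-5-methoxyphenyl]-5,6,7-trimethoxychromen-4-one A3.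
- In its favour: the three ring B oxygens emerge chemically distinct (free hydroxyl at C2', methyl ether at C5', tert-butyl ether at C4'). Terminal alkynes normally place their substituent next to the new hydroxyl, which is the arrangement needed. The tert-butyl ether should fall in the same aluminium halide treatment as the C5 and C6 methyl ethers, so no hydrogenolysis is needed. With O-methylation at C2' and one deprotection, the endgame is the equal of the chosen plan in length.
- Against it here: ring B is a plain trialkoxybenzene that 6 supplies in three steps. A1 is an electron-poor, base-sensitive alkyne of a class that tends to react less cleanly in this benzannulation than simple acetylenes. A2 is an air-sensitive alkoxyvinyl carbene that needs stoichiometric zerovalent chromium.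
- Structure: the hard part, pentasubstituted ring A, is not addressed but moved into the making of A1.
- Mechanism: both plans use a cascade whose regiochemistry is set by polarisation of a triple bond, but the chosen one needs only fluoride.
- Step economy: A1 and A2 each take several steps, so the route would be clearly longer.

Alternative 2: Ring A is grown onto a monocyclic pyranone.
- Cut: C8–C8a and C5–C4a.
- Forward key step: 2-[4-(benzyloxy)-2,5-dimethoxyphenyl]-6-(tributylstannyl)pyran-4-one A4 would be coupled with racemic 4-chloro-2,3-dimethoxycyclobut-2-en-1-one A5 under PdCl2(PhCN)2 and tri(2-furyl)phosphine (Stille coupling, C8–C8a). On heating, the four-membered ring would open to a dienylketene whose ketene carbon closes on C4a in a six-electron electrocyclisation. Tautomerisation would give 2-[4-(benzyloxy)-2,5-dimethoxyphenyl]-5-hydroxy-6,7-dimethoxychromen-4-one A6.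
- In its favour: the positions of the ring A oxygens follow from connectivity and not from a selectivity, and O5 arrives as a free hydroxyl. On both points it is better than the chosen plan, which relies on the polarisation of 14 and must cleave the C5 ether afterwards.
- Against it here: O6 and O7 both arrive as methyl ethers, so C6 must still be demethylated beside C7 with an aluminium halide. The endgame is therefore equal, not shorter. A4 needs a regioselective metalation and stannylation at C6 and brings stoichiometric tin. A5 is a sensitive compound that itself takes several steps.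
- Mechanism: thermal pericyclic steps are at least as dependable as the anionic cascade, so the two are equal here.
- Step economy: both partners are several steps from commercial material, whereas 5 is two steps from 1, so the alternative is longer.

Alternative 3: Only O1–C8a is cut, and it is made by C–H functionalisation.
- Forward key step: 1-[4-(benzyloxy)-2,5-dimethoxyphenyl]-3-(3-hydroxy-2,4-dimethoxyphenyl)propane-1,3-dione A7 would be oxidised by two electrons at a carbon anode in hexafluoroisopropanol. The enol oxygen would trap the phenoxenium ion at the carbon para to the hydroxyl (C8a). Loss of a proton would give 2-[4-(benzyloxy)-2,5-dimethoxyphenyl]-6-hydroxy-5,7-dimethoxychromen-4-one A8.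
- In its favour: no leaving group is needed at C8a and no reagent waste arises. O6 arrives free, so only the peri ether at C5, the easiest to cleave, remains. On the endgame it is better than the chosen plan. A7 comes from a standard Claisen-type condensation.
- Against it here: para trapping with rearomatisation competes with capture by solvent and with dearomatised quinone-type products, the more so as the phenol is flanked by two methoxy groups. Ring B, a 1,2,4-trialkoxybenzene, should be oxidised at a potential no higher than the acylated phenol ring, so the wrong ring may react. The ring A ketone is not a cheap symmetric arene like 1 and needs its own synthesis.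
- Structure: equal in convergence, since two aryl halves are joined through a three-carbon unit.
- Mechanism: less secure, because close analogies for anodic closure of a diketone enol para to a phenol are few.
- Step economy: comparable or slightly longer.

Key step: step 7

Remark: 18 has no stereocentre, so no configuration has to be set or kept; the silylation, silyl shift and triflation of step 2 are run in one flask and counted as one step.

Step 1
Reactants: 1 3,4,5-trimethoxyphenol
Product: 2 2-bromo-3,4,5-trimethoxyphenol
Conditions: NBS (1.0 equiv), CH2Cl2, −78 °C to 0 °C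
Reagents that add atoms: N-bromosuccinimide, O=C1CCC(=O)N1Br
Why: Electrophilic aromatic bromination ortho to the free hydroxyl; the para position is blocked and the two ortho positions are equivalent by symmetry, so only one monobromide can form, and one equivalent at low temperature should hold back dibromination.

Step 2
Reactants: 2 2-bromo-3,4,5-trimethoxyphenol
Product: 5 3,4,5-trimethoxy-2-(trimethylsilyl)phenyl trifluoromethanesulfonate, via (2-bromo-3,4,5-trimethoxyphenoxy)trimethylsilane 3 (not isolated), via lithium 3,4,5-trimethoxy-2-(trimethylsilyl)phenoxide 4 (not isolated)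
Conditions: HMDS, THF, reflux; evaporate; n-BuLi, THF, −78 °C; Tf2O, −78 °C to rt
Reagents that add atoms: hexamethyldisilazane, C[Si](C)(C)N[Si](C)(C)C; trifluoromethanesulfonic anhydride, O=S(=O)(OS(=O)(=O)C(F)(F)F)C(F)(F)F
Why: O-Silylation, then bromine–lithium exchange and a 1,3 O-to-C silyl shift (retro-Brook rearrangement) driven by the change from aryl anion to phenoxide, then O-triflation of that phenoxide; this is the standard one-flask entry to ortho-silylaryl triflates from ortho-bromophenols.

Step 3
Reactants: 6 2,5-dimethoxybenzaldehyde
Product: 8 2,5-dimethoxyphenol, via 2,5-dimethoxyphenyl formate 7 (not isolated)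
Conditions: mCPBA, CH2Cl2, 0 °C to rt; then aq. KOH, MeOH, rt; H3O+
Reagents that add atoms: 3-chloroperoxybenzoic acid, O=C(OO)c1cccc(Cl)c1
Why: Baeyer–Villiger oxidation of an electron-rich benzaldehyde (Dakin-type), in which the dialkoxyaryl group migrates in preference to hydrogen; the aryl formate is saponified in the same flask.

Step 4
Reactants: 8 2,5-dimethoxyphenol; 9 benzyl bromide
Product: 10 2-(benzyloxy)-1,4-dimethoxybenzene
Conditions: BnBr, K2CO3, DMF, rt
Reagents that add atoms: benzyl bromide (9), BrCc1ccccc1
Why: Williamson ether synthesis on the phenoxide.

Step 5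
Reactants: 10 2-(benzyloxy)-1,4-dimethoxybenzene
Product: 11 1-(benzyloxy)-4-iodo-2,5-dimethoxybenzene
Conditions: NIS, TFA (cat.), MeCN, rt
Reagents that add atoms: N-iodosuccinimide, O=C1CCC(=O)N1I
Why: Electrophilic aromatic iodination; the carbon para to the benzyloxy group and ortho to a methoxy group is the most activated and least hindered site, the same one a 1,2,4-trialkoxybenzene offers to electrophiles.

Step 6
Reactants: 11 1-(benzyloxy)-4-iodo-2,5-dimethoxybenzene; 12 propiolic acid
Product: 13 3-[4-(benzyloxy)-2,5-dimethoxyphenyl]prop-2-ynoic acid
Conditions: Pd(PPh3)4 (5 mol%), DBU (2.4 equiv), DMSO, 40 °C; then aq. HCl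
Reagents that add atoms: propiolic acid (12), C#CC(=O)O
Why: Copper-free Sonogashira-type coupling of an aryl iodide with the terminal C–H of propiolic acid on zerovalent palladium; as the DBU carboxylate and at low temperature the acid group should be kept and not lost by decarboxylation.

Step 7
Reactants: 5 3,4,5-trimethoxy-2-(trimethylsilyl)phenyl trifluoromethanesulfonate; 13 3-[4-(benzyloxy)-2,5-dimethoxyphenyl]prop-2-ynoic acid
Product: 16 2-[4-(benzyloxy)-2,5-dimethoxyphenyl]-5,6,7-trimethoxychromen-4-one, via 3,4,5-trimethoxybenzyne 14 (not isolated), via caesium ortho-ynoylphenoxide 15 (not isolated)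
Conditions: CsF (4 equiv), 5 (1.5 equiv), THF, 125 °C, sealed tube
Reagents that add atoms: none
Why: Fluoride attacks silicon of 5 and triflate leaves, giving aryne 14; the caesium carboxylate of 13 adds through oxygen at the aryne carbon remote from the flanking methoxy group (future C8a), because the inductively withdrawing C5 oxygen stabilises the developing carbanion on the carbon next to it (future C4a). That aryl anion attacks its own ester carbonyl through a strained four-membered alkoxide, which opens to the ortho-ynoyl phenoxide 15, so that C4a–C4 is formed and the acyl C–O bond of the acid is given up. The phenoxide oxygen then adds to the alkyne carbon bearing ring B in a 6-endo-dig oxa-Michael addition that closes ring C (O1–C2), and protonation at C3 should give 16. The closest known reaction type is the formal insertion of arynes into the C–O bond of carboxylic acids to give ortho-hydroxyaryl ketones, in its extension to arylpropiolic acids as a flavone synthesis. No stereocentre is formed. The step needs regioselective attack on the aryne, acyl transfer faster than protonation of the aryl anion, and 6-endo over 5-exo closure. The first is secured by the C5 methoxy group, the second by the hot aprotic medium in which CsF holds the acid as its caesium salt, and the third by the polarisation of the ynone, whose carbonyl makes the ring B-bearing carbon the electrophilic one.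

Step 8
Reactants: 16 2-[4-(benzyloxy)-2,5-dimethoxyphenyl]-5,6,7-trimethoxychromen-4-one
Product: 17 2-(4-hydroxy-2,5-dimethoxyphenyl)-5,6,7-trimethoxychromen-4-one
Conditions: H2 (1 atm), 10% Pd/C, EtOAc–MeOH, rt
Reagents that add atoms: none
Why: Hydrogenolysis of a benzyl aryl ether; the C2=C3 bond of a flavone is part of a vinylogous ester and should not be reduced under these conditions, and removing benzyl here keeps a benzylic electrophile out of the Lewis-acid step.

Step 9
Reactants: 17 2-(4-hydroxy-2,5-dimethoxyphenyl)-5,6,7-trimethoxychromen-4-one
Product: 18 5,6-dihydroxy-2-(4-hydroxy-2,5-dimethoxyphenyl)-7-methoxychromen-4-one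
Conditions: AlBr3 (excess), MeCN, 0 °C to 60 °C; then 2 M HCl, 60 °C
Reagents that add atoms: none
Why: Chelation-directed aryl methyl ether cleavage by an aluminium halide: aluminium held between the C4 carbonyl and O5 activates the C5 methyl ether toward bromide, and the resulting aluminium phenoxide passes the Lewis acid to the C6 methoxy group, which its two ortho neighbours twist out of the ring plane and make the most basic remaining ether. The C7, C2' and C5' ethers lack this assistance and should survive under controlled time and temperature.

Compound list

1 | 3,4,5-trimethoxyphenol | COc1cc(O)cc(OC)c1OC | starting material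
2 | 2-bromo-3,4,5-trimethoxyphenol | COc1cc(O)c(Br)c(OC)c1OC | intermediate
3 | (2-bromo-3,4,5-trimethoxyphenoxy)trimethylsilane | COc1cc(O[Si](C)(C)C)c(Br)c(OC)c1OC | intermediate
4 | lithium 3,4,5-trimethoxy-2-(trimethylsilyl)phenoxide | [Li+].COc1cc([O-])c([Si](C)(C)C)c(OC)c1OC | intermediate
5 | 3,4,5-trimethoxy-2-(trimethylsilyl)phenyl trifluoromethanesulfonate | COc1cc(OS(=O)(=O)C(F)(F)F)c([Si](C)(C)C)c(OC)c1OC | intermediate
6 | 2,5-dimethoxybenzaldehyde | COc1ccc(OC)c(C=O)c1 | starting material
7 | 2,5-dimethoxyphenyl formate | COc1ccc(OC)c(OC=O)c1 | intermediate
8 | 2,5-dimethoxyphenol | COc1ccc(OC)c(O)c1 | intermediate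
9 | benzyl bromide | BrCc1ccccc1 | starting material
10 | 2-(benzyloxy)-1,4-dimethoxybenzene | COc1ccc(OC)c(OCc2ccccc2)c1 | intermediate
11 | 1-(benzyloxy)-4-iodo-2,5-dimethoxybenzene | COc1cc(OCc2ccccc2)c(OC)cc1I | intermediate
12 | propiolic acid | C#CC(=O)O | starting material
13 | 3-[4-(benzyloxy)-2,5-dimethoxyphenyl]prop-2-ynoic acid | OC(=O)C#Cc1cc(OC)c(OCc2ccccc2)cc1OC | intermediate
14 | 3,4,5-trimethoxybenzyne (1,2-didehydro-3,4,5-trimethoxybenzene) | COC1=C(OC)C(OC)=CC#C1 | intermediate
15 | caesium 2-{3-[4-(benzyloxy)-2,5-dimethoxyphenyl]prop-2-ynoyl}-3,4,5-trimethoxyphenolate | [Cs+].COc1cc([O-])c(C(=O)C#Cc2cc(OC)c(OCc3ccccc3)cc2OC)c(OC)c1OC | intermediate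
16 | 2-[4-(benzyloxy)-2,5-dimethoxyphenyl]-5,6,7-trimethoxychromen-4-one | COc1cc(-c2cc(=O)c3c(OC)c(OC)c(OC)cc3o2)c(OC)cc1OCc1ccccc1 | intermediate
17 | 2-(4-hydroxy-2,5-dimethoxyphenyl)-5,6,7-trimethoxychromen-4-one | COc1cc(-c2cc(=O)c3c(OC)c(OC)c(OC)cc3o2)c(OC)cc1O | intermediate
18 | 5,6-dihydroxy-2-(4-hydroxy-2,5-dimethoxyphenyl)-7-methoxychromen-4-one | COc1cc(-c2cc(=O)c3c(O)c(O)c(OC)cc3o2)c(OC)cc1O | target

Total step count: 9 (steps 1 and 2 to 5; steps 3 to 6 to 13; steps 7 to 9 in common). Longest linear sequence: 7 steps, from 6 to 18 through steps 3 to 9.

Least certain steps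

Step 7 (key step). The most likely failures are three. The aryl anion may be protonated before it reaches the ester carbonyl, which leaves a simple O-aryl ester. The carboxylate may attack the other aryne carbon, which would place the oxygens at C6, C7 and C8. The phenoxide may close 5-exo instead of 6-endo. Thermal loss of CO2 from the propiolate is a further drain at 125 °C. The fallback builds ring C by condensation instead of aryne insertion; it sets out from 1 and 10 and comes back to the route at 16. Friedel–Crafts C-acetylation of 1 ortho to the hydroxyl (Ac2O, BF3·OEt2, 90 °C) should give 1-(6-hydroxy-2,3,4-trimethoxyphenyl)ethan-1-one F1. Vilsmeier formylation of 10 (POCl3, DMF) should give 4-(benzyloxy)-2,5-dimethoxybenzaldehyde F2. Claisen–Schmidt condensation of the two (KOH, EtOH, rt) should give (E)-3-[4-(benzyloxy)-2,5-dimethoxyphenyl]-1-(6-hydroxy-2,3,4-trimethoxyphenyl)prop-2-en-1-one F3. Oxidative cyclisation with I2 (cat.) in DMSO at 130 °C should then form O1–C2 and the C2=C3 bond to give 16.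

Step 9. The likely failure is loss of selectivity among five methyl ethers. The reaction may stop after the peri ether at C5, or it may go on to the C7 ether or to the C5' ether beside the aluminium phenoxide of ring B. Only the C5 ether has true carbonyl chelation, and the C6 ether depends on a weaker, conformational effect. The fallback replaces selective demethylation by protecting groups chosen in advance; it sets out from 13 and 9 and comes back at 18. 2,3-Dihydroxy-4-methoxybenzaldehyde F4 would be dibenzylated with 9 (K2CO3, DMF) to 2,3-bis(benzyloxy)-4-methoxybenzaldehyde F5. Baeyer–Villiger oxidation and saponification (mCPBA, then KOH, MeOH) should give 2,3-bis(benzyloxy)-4-methoxyphenol F6. Bromination at the only open position ortho to the hydroxyl (NBS, CH2Cl2, −78 °C) should give 2,3-bis(benzyloxy)-6-bromo-4-methoxyphenol F7. The one-flask sequence of step 2 (HMDS; n-BuLi; Tf2O) should give 2,3-bis(benzyloxy)-4-methoxy-6-(trimethylsilyl)phenyl trifluoromethanesulfonate F8. Under the conditions of step 7, F8 and 13 should give 5,6-bis(benzyloxy)-2-[4-(benzyloxy)-2,5-dimethoxyphenyl]-7-methoxychromen-4-one F9, the benzyloxy group beside the aryne playing the directing role of the C5 methoxy group. One hydrogenolysis (H2, 10% Pd/C) then frees O5, O6 and O4' together and gives 18. The price is a longer and less symmetric route to the aryne precursor.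

Step 6. The likely failures are decarboxylation of the propiolate followed by a second coupling to a diarylalkyne, and slow oxidative addition into an electron-rich, ortho-substituted aryl iodide. The fallback replaces cross-coupling by aldehyde homologation (Corey–Fuchs sequence); it sets out from 10 and comes back at 13. Vilsmeier formylation of 10 should give 4-(benzyloxy)-2,5-dimethoxybenzaldehyde F2, the aldehyde already described under step 7. CBr4 and PPh3 in CH2Cl2 at 0 °C should give 1-(benzyloxy)-4-(2,2-dibromoethenyl)-2,5-dimethoxybenzene F10. n-BuLi (2.2 equiv) in THF at −78 °C followed by CO2 and acidic work-up should give 13.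

Step 2. The likely failure is an incomplete silyl shift or protonation of the aryllithium by adventitious acid, which would end in a triflate without silicon; the very electron-rich ring also makes the bromophenol 2 prone to oxidation during handling. The fallback replaces halogen–metal exchange by directed ortho-metalation and avoids 2 altogether; it sets out from 1 and comes back at 5. Isopropyl isocyanate and Et3N should give 3,4,5-trimethoxyphenyl N-isopropylcarbamate F11. N-Silylation in the flask (TBSOTf, TMEDA), lithiation (n-BuLi, TMEDA, Et2O, −78 °C) between the carbamate and the C3 methoxy group, and TMSCl should give 3,4,5-trimethoxy-2-(trimethylsilyl)phenyl N-isopropylcarbamate F12. Cleavage with Et2NH and DBU in MeCN at 40 °C should free 3,4,5-trimethoxy-2-(trimethylsilyl)phenol F13, which PhNTf2 would triflate in the same flask to 5.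

Further compounds

F1 | step 7 | 1-(6-hydroxy-2,3,4-trimethoxyphenyl)ethan-1-one | COc1cc(O)c(C(C)=O)c(OC)c1OC
F2 | step 7 | 4-(benzyloxy)-2,5-dimethoxybenzaldehyde | COc1cc(OCc2ccccc2)c(OC)cc1C=O
F3 | step 7 | (E)-3-[4-(benzyloxy)-2,5-dimethoxyphenyl]-1-(6-hydroxy-2,3,4-trimethoxyphenyl)prop-2-en-1-one | COc1cc(O)c(C(=O)/C=C/c2cc(OC)c(OCc3ccccc3)cc2OC)c(OC)c1OC
F4 | step 9 | 2,3-dihydroxy-4-methoxybenzaldehyde | COc1ccc(C=O)c(O)c1O
F5 | step 9 | 2,3-bis(benzyloxy)-4-methoxybenzaldehyde | COc1ccc(C=O)c(OCc2ccccc2)c1OCc1ccccc1
F6 | step 9 | 2,3-bis(benzyloxy)-4-methoxyphenol | COc1ccc(O)c(OCc2ccccc2)c1OCc1ccccc1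
F7 | step 9 | 2,3-bis(benzyloxy)-6-bromo-4-methoxyphenol | COc1cc(Br)c(O)c(OCc2ccccc2)c1OCc1ccccc1
F8 | step 9 | 2,3-bis(benzyloxy)-4-methoxy-6-(trimethylsilyl)phenyl trifluoromethanesulfonate | COc1cc([Si](C)(C)C)c(OS(=O)(=O)C(F)(F)F)c(OCc2ccccc2)c1OCc1ccccc1
F9 | step 9 | 5,6-bis(benzyloxy)-2-[4-(benzyloxy)-2,5-dimethoxyphenyl]-7-methoxychromen-4-one | COc1cc(-c2cc(=O)c3c(OCc4ccccc4)c(OCc4ccccc4)c(OC)cc3o2)c(OC)cc1OCc1ccccc1
F10 | step 6 | 1-(benzyloxy)-4-(2,2-dibromoethenyl)-2,5-dimethoxybenzene | COc1cc(OCc2ccccc2)c(OC)cc1C=C(Br)Br
F11 | step 2 | 3,4,5-trimethoxyphenyl N-isopropylcarbamate | COc1cc(OC(=O)NC(C)C)cc(OC)c1OC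
F12 | step 2 | 3,4,5-trimethoxy-2-(trimethylsilyl)phenyl N-isopropylcarbamate | COc1cc(OC(=O)NC(C)C)c([Si](C)(C)C)c(OC)c1OC
F13 | step 2 | 3,4,5-trimethoxy-2-(trimethylsilyl)phenol | COc1cc(O)c([Si](C)(C)C)c(OC)c1OC
A1 | alternative 1 | 2-ethynyl-5,6,7-trimethoxychromen-4-one | C#Cc1cc(=O)c2c(OC)c(OC)c(OC)cc2o1
A2 | alternative 1 | pentacarbonyl[(1-tert-butoxyethenyl)(methoxy)methylidene]chromium, (CO)5Cr=C(OMe)C(OtBu)=CH2 | COC(C(=C)OC(C)(C)C)=[Cr](=C=O)(=C=O)(=C=O)(=C=O)=C=O
A3 | alternative 1 | 2-[4-(tert-butoxy)-2-hydroxy-5-methoxyphenyl]-5,6,7-trimethoxychromen-4-one | COc1cc(-c2cc(=O)c3c(OC)c(OC)c(OC)cc3o2)c(O)cc1OC(C)(C)C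
A4 | alternative 2 | 2-[4-(benzyloxy)-2,5-dimethoxyphenyl]-6-(tributylstannyl)pyran-4-one | CCCC[Sn](CCCC)(CCCC)c1cc(=O)cc(-c2cc(OC)c(OCc3ccccc3)cc2OC)o1
A5 | alternative 2 | 4-chloro-2,3-dimethoxycyclobut-2-en-1-one (racemic) | COC1=C(OC)C(Cl)C1=O
A6 | alternative 2 | 2-[4-(benzyloxy)-2,5-dimethoxyphenyl]-5-hydroxy-6,7-dimethoxychromen-4-one | COc1cc(-c2cc(=O)c3c(O)c(OC)c(OC)cc3o2)c(OC)cc1OCc1ccccc1
A7 | alternative 3 | 1-[4-(benzyloxy)-2,5-dimethoxyphenyl]-3-(3-hydroxy-2,4-dimethoxyphenyl)propane-1,3-dione | COc1ccc(C(=O)CC(=O)c2cc(OC)c(OCc3ccccc3)cc2OC)c(OC)c1O
A8 | alternative 3 | 2-[4-(benzyloxy)-2,5-dimethoxyphenyl]-6-hydroxy-5,7-dimethoxychromen-4-one | COc1cc(-c2cc(=O)c3c(OC)c(O)c(OC)cc3o2)c(OC)cc1OCc1ccccc1
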